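**Plan**
1. Cuts: the two equivalent alkenes C7=C8 and C7'=C8' (carotenoid numbering) go first. This splits the C40 nonaene into the C20 dialdehyde C8–C8' and two copies of one C10 ring sulfone. The C6–C7 bond of that sulfone is cut second.
2. Enabling feature: in each six-membered ε ring the stereocentre C6 is allylic to the ring alkene C4=C5 and bears the exocyclic carbon C7. The array C7–C6–C5=C4 is what a [3,3] shift leaves when an acetate-type ester sits on C4 of the transposed C5=C6 cyclohexenol.
3. Forward order: the carbocycle is bought and no ring is formed. The sequence is ketone, carbinol, tosylacetate, rearranged sulfone. Both sulfone units are then attached to the two chain ends in one flask, both alkenes are released together, and the chain is equilibrated to all-E.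
4. Stereochemistry: a catalyst-controlled CBS reduction sets C4 (S), and the suprafacial shift relays it to C6 (R). C6 and C6' are the same building block used twice, and no later step touches them.

Key step: step 3

Assumption: carotenoid numbering is used for ring and chain atoms throughout, and 2,4,4-trimethylcyclohex-2-enone, tosylacetic acid and crocetin dialdehyde are taken as catalogue chemicals.

**Step 1**
Reactants: 1 2,4,4-trimethylcyclohex-2-en-1-one
Product: 2 (1S)-2,4,4-trimethylcyclohex-2-en-1-ol
Conditions: (3aR)-1-methyl-3,3-diphenyltetrahydro-1H,3H-pyrrolo[1,2-c][1,3,2]oxazaborole ((R)-Me-CBS, 10 mol %), BH3·SMe2 (0.6 equiv), THF, 0 °C; aq NH4Cl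
Reagents that add atoms: none
Why: Corey–Bakshi–Shibata reduction, in which the ketone binds the catalyst boron with its larger, methyl-bearing alkenyl flank turned away from the catalyst, so the coordinated borane delivers hydride to one carbonyl face and the (R)-catalyst should give the S carbinol (as with aryl/alkenyl versus CH2 ketones), while the trisubstituted alkene next to the quaternary carbon resists hydroboration.

**Step 2**
Reactants: 2 (1S)-2,4,4-trimethylcyclohex-2-en-1-ol; 3 2-(4-methylbenzenesulfonyl)acetic acid (tosylacetic acid)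
Product: 4 (1S)-2,4,4-trimethylcyclohex-2-en-1-yl 2-(4-methylbenzenesulfonyl)acetate
Conditions: N,N'-dicyclohexylcarbodiimide (1.1 equiv), 4-(dimethylamino)pyridine (5 mol %), CH2Cl2, 0 °C → rt
Reagents that add atoms: none
Why: Steglich esterification acylates the hydroxyl oxygen and never breaks the C4–O bond, so the S configuration is carried over unchanged.

**Step 3**
Reactants: 4 (1S)-2,4,4-trimethylcyclohex-2-en-1-yl 2-(4-methylbenzenesulfonyl)acetate
Product: 7 1-methyl-4-({[(1R)-2,6,6-trimethylcyclohex-2-en-1-yl]methyl}sulfonyl)benzene, via silyl ketene acetal 5 (not isolated), via rearranged trimethylsilyl ester 6 (not isolated)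
Conditions: N,O-bis(trimethylsilyl)acetamide (1.5 equiv), KOAc (10 mol %), PhMe, 110 °C; aq NaHCO3; recrystallisation
Reagents that add atoms: N,O-bis(trimethylsilyl)acetamide, CC(=N[Si](C)(C)C)O[Si](C)(C)C (supplies the Me3Si group of 5 and 6 only; none of its atoms stays in 7)
Why: Acetate-activated silylation of the acidic sulfonylacetate gives ketene acetal 5, which undergoes a concerted [3,3]-sigmatropic shift through a six-membered cyclic transition state (C4–O breaks, C7 bonds to C6, the ring alkene moves from C5=C6 to C4=C5), after which acetate desilylates ester 6, the carboxylate loses CO2 and the sulfonyl carbanion is protonated to 7. The closest known reaction type is the decarboxylative Ireland–Claisen rearrangement of allylic arylsulfonylacetates to homoallylic sulfones, established for secondary allylic esters. No ring is closed, since the cyclohexene only serves as the template across which the bond is relayed. The one new stereocentre, C6, is controlled by the carbinol centre C4: the tethered ketene acetal can reach C6 only on the ring face that carries the oxygen, so S at C4 becomes R at C6 whether the transition state is chair-like or boat-like, and the transient centre at C7 of 6 is erased by decarboxylation. The step needs the pericyclic path to outrun ionisation or elimination of the allylic ester, which would cost enantiopurity, and this is favoured by the non-polar, near-neutral medium and by the vinylic C5 methyl, whose A(1,2) strain holds the acyloxy group pseudoaxial above the alkene. Regiochemistry is not at issue because C6 is the only allyl terminus, and the crystalline aryl sulfone can be recrystallised to raise its enantiopurity before two copies are joined.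

**Step 4**
Reactants: 7 1-methyl-4-({[(1R)-2,6,6-trimethylcyclohex-2-en-1-yl]methyl}sulfonyl)benzene (2.2 equiv); 8 crocetin dialdehyde, (2E,4E,6E,8E,10E,12E,14E)-2,6,11,15-tetramethylhexadeca-2,4,6,8,10,12,14-heptaenedial
Product: 11 (6R,6'R)-7,7'-bis(4-methylbenzenesulfonyl)-7,8,7',8'-tetrahydro-ε,ε-carotene-8,8'-diyl dibenzoate (epimers at C7/C8/C7'/C8'), via lithiated sulfone 9 (not isolated), via dilithium bis-alkoxide 10 (not isolated)
Conditions: 7, n-BuLi (2.2 equiv), THF, −78 → −20 → −78 °C; 8 in THF, −78 °C, dark; BzCl (3 equiv), −78 → −20 °C; aq NaHCO3; rapid filtration through neutral alumina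
Reagents that add atoms: benzoyl chloride, O=C(Cl)c1ccccc1; n-butyllithium, [Li]CCCC (lithium in 9 and 10 only)
Why: Addition stage of the Julia–Lythgoe olefination, in which the carbanion is generated at C7 and not at the stereocentre C6, adds 1,2 to both enal termini as cyclogeranyl-type sulfone anions do with 2-methyl enals, and is locked by cold acylation before retro-addition, the four new centres being left uncontrolled because the next step destroys them.

**Step 5**
Reactants: 11 (6R,6'R)-7,7'-bis(4-methylbenzenesulfonyl)-7,8,7',8'-tetrahydro-ε,ε-carotene-8,8'-diyl dibenzoate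
Product: 12 (6R,6'R)-ε,ε-carotene as a mixture of chain E/Z isomers
Conditions: SmI2 (0.1 M in THF, added until its colour persists, ca. 5 equiv), HMPA, THF, −78 °C, Ar, dark, no proton source; aq NaHCO3
Reagents that add atoms: none
Why: Reductive-elimination stage of the Julia–Lythgoe olefination with divalent samarium, where two electrons per terminus expel sulfinate and benzoate, and whichever group leaves first the resulting carbanion has the other as a β or vinylogous leaving group, so all paths converge on the conjugated nonaene with a preference for E at C7=C8, while the aprotic, base-free medium avoids a vinyl sulfone pathway and leaves the doubly allylic C6–H untouched.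

**Step 6**
Reactants: 12 (6R,6'R)-ε,ε-carotene as a mixture of chain E/Z isomers
Product: 13 (all-E,6R,6'R)-ε,ε-carotene (target)
Conditions: I2 (2 mol %), PhMe, visible light, rt, N2; aq Na2S2O3; crystallisation from CH2Cl2–MeOH (mother liquors re-equilibrated)
Reagents that add atoms: none
Why: Iodine-atom-catalysed stereomutation of polyenes, in which reversible iodine-atom addition lets the chain bonds rotate, the congested 7Z forms drain towards E, the least soluble all-E isomer is collected by crystallisation, and the sp3 centres C6 and C6' take no part.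

**Compound list**
1 | 2,4,4-trimethylcyclohex-2-en-1-one | CC1=CC(C)(C)CCC1=O | starting material
2 | (1S)-2,4,4-trimethylcyclohex-2-en-1-ol | O[C@@H]1C(C)=CC(C)(C)CC1 | intermediate
3 | 2-(4-methylbenzenesulfonyl)acetic acid | Cc1ccc(cc1)S(=O)(=O)CC(=O)O | starting material
4 | (1S)-2,4,4-trimethylcyclohex-2-en-1-yl 2-(4-methylbenzenesulfonyl)acetate | Cc1ccc(cc1)S(=O)(=O)CC(=O)O[C@@H]1C(C)=CC(C)(C)CC1 | intermediate
5 | trimethyl({2-(4-methylbenzenesulfonyl)-1-{[(1S)-2,4,4-trimethylcyclohex-2-en-1-yl]oxy}ethenyl}oxy)silane (ketene acetal geometry open) | Cc1ccc(cc1)S(=O)(=O)C=C(O[Si](C)(C)C)O[C@@H]1C(C)=CC(C)(C)CC1 | intermediate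
6 | trimethylsilyl 2-(4-methylbenzenesulfonyl)-2-[(1R)-2,6,6-trimethylcyclohex-2-en-1-yl]acetate (epimers at the sulfonyl carbon) | CC1=CCCC(C)(C)[C@H]1C(C(=O)O[Si](C)(C)C)S(=O)(=O)c1ccc(C)cc1 | intermediate
7 | 1-methyl-4-({[(1R)-2,6,6-trimethylcyclohex-2-en-1-yl]methyl}sulfonyl)benzene | CC1=CCCC(C)(C)[C@H]1CS(=O)(=O)c1ccc(C)cc1 | intermediate
8 | crocetin dialdehyde (8,8'-diapocarotene-8,8'-dial) | O=C/C(C)=C/C=C/C(C)=C/C=C/C=C(C)/C=C/C=C(C)/C=O | starting material
9 | {(4-methylbenzenesulfonyl)[(1R)-2,6,6-trimethylcyclohex-2-en-1-yl]methyl}lithium | CC1=CCCC(C)(C)[C@H]1C([Li])S(=O)(=O)c1ccc(C)cc1 | intermediate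
10 | dilithium (6R,6'R)-7,7'-bis(4-methylbenzenesulfonyl)-7,8,7',8'-tetrahydro-ε,ε-carotene-8,8'-diolate | CC1=CCCC(C)(C)[C@H]1C(S(=O)(=O)c1ccc(C)cc1)C(O[Li])/C(C)=C/C=C/C(C)=C/C=C/C=C(C)/C=C/C=C(C)/C(O[Li])C(S(=O)(=O)c1ccc(C)cc1)[C@H]1C(C)=CCCC1(C)C | intermediate
11 | (6R,6'R)-7,7'-bis(4-methylbenzenesulfonyl)-7,8,7',8'-tetrahydro-ε,ε-carotene-8,8'-diyl dibenzoate | CC1=CCCC(C)(C)[C@H]1C(S(=O)(=O)c1ccc(C)cc1)C(OC(=O)c1ccccc1)/C(C)=C/C=C/C(C)=C/C=C/C=C(C)/C=C/C=C(C)/C(OC(=O)c1ccccc1)C(S(=O)(=O)c1ccc(C)cc1)[C@H]1C(C)=CCCC1(C)C | intermediate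
12 | (6R,6'R)-ε,ε-carotene, chain geometry not uniform | CC1=CCCC(C)(C)[C@H]1C=CC(C)=CC=CC(C)=CC=CC=C(C)C=CC=C(C)C=C[C@H]1C(C)=CCCC1(C)C | intermediate
13 | (all-E,6R,6'R)-ε,ε-carotene | CC1=CCCC(C)(C)[C@H]1/C=C/C(C)=C/C=C/C(C)=C/C=C/C=C(C)/C=C/C=C(C)/C=C/[C@H]1C(C)=CCCC1(C)C | target

Total step count: 6
Longest linear sequence: 6 steps (1 → 2 → 4 → 7 → 11 → 12 → 13)

**Steps most likely to fail**

**Step 3.** The shift has to form a bond at C6 next to the quaternary C1. It may therefore be slower than thermal elimination or ionisation of the allylic ester, with loss of material and erosion of enantiopurity.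
- The fallback sets out from 2 and returns at 7. The carbon is delivered by a Wittig–Still [2,3]-rearrangement, which runs at −78 °C and is likewise suprafacial.
- Alcohol 2 is O-alkylated with Bu3SnCH2I (KH, THF) to tributyl({[(1S)-2,4,4-trimethylcyclohex-2-en-1-yl]oxy}methyl)stannane F1.
- Tin–lithium exchange with n-BuLi releases the oxymethyl carbanion, which rearranges on the oxygen-bearing face to [(1R)-2,6,6-trimethylcyclohex-2-en-1-yl]methanol F2.
- Hata thioetherification with di-p-tolyl disulfide and PBu3 gives 1-methyl-4-({[(1R)-2,6,6-trimethylcyclohex-2-en-1-yl]methyl}sulfanyl)benzene F3.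
- Oxidation at sulfur with H2O2 and catalytic (NH4)6Mo7O24 then gives 7.

**Step 4.** Addition of the encumbered carbanion to the electron-rich, sparingly soluble polyene dialdehyde is reversible. Retro-addition before acylation, or arrest after only one terminus has reacted, may dominate.
- The fallback sets out from 7 and returns at 11. The C7–C8 bonds are made by acylation, which becomes irreversible because the product is deprotonated as it forms.
- Lithiated 7 (n-BuLi, with LiN(SiMe3)2 as extra base, THF) is acylated by both ester groups of dimethyl crocetinate to (6R,6'R)-7,7'-bis(4-methylbenzenesulfonyl)-7,8,7',8'-tetrahydro-ε,ε-carotene-8,8'-dione F4.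
- Luche reduction (NaBH4, CeCl3·7H2O, MeOH–THF) gives (6R,6'R)-7,7'-bis(4-methylbenzenesulfonyl)-7,8,7',8'-tetrahydro-ε,ε-carotene-8,8'-diol F5.
- Benzoylation (BzCl, pyridine, 4-(dimethylamino)pyridine) then gives 11.

**Step 5.** Electron transfer may continue into the long chromophore. Over-reduction of the polyene, protonation of delocalised carbanions or an incomplete second elimination could then compete.
- The fallback sets out from 7 and returns at 12. The reductive elimination is done on a short C5 enal, and the polyene is completed afterwards by a non-reductive double Wittig reaction (C15 + C10 + C15).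
- Lithiated 7 is added to (E)-4-[(tert-butyldimethylsilyl)oxy]-2-methylbut-2-enal and trapped with BzCl to give (3E)-5-[(tert-butyldimethylsilyl)oxy]-3-methyl-1-(4-methylbenzenesulfonyl)-1-[(1R)-2,6,6-trimethylcyclohex-2-en-1-yl]pent-3-en-2-yl benzoate F6.
- SmI2–HMPA converts it into tert-butyldimethyl({(2E,4E)-3-methyl-5-[(1R)-2,6,6-trimethylcyclohex-2-en-1-yl]penta-2,4-dien-1-yl}oxy)silane F7.
- PPh3·HBr in MeOH removes the silyl group and captures the dienylic cation as {(2E,4E)-3-methyl-5-[(1R)-2,6,6-trimethylcyclohex-2-en-1-yl]penta-2,4-dien-1-yl}triphenylphosphonium bromide F8.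
- Two equivalents of this salt condense with (2E,4E,6E)-2,7-dimethylocta-2,4,6-trienedial (NaOMe, MeOH–CH2Cl2, 0 °C) to give 12, which enters step 6.

**Further compounds**
F1 | step 3 | tributyl({[(1S)-2,4,4-trimethylcyclohex-2-en-1-yl]oxy}methyl)stannane | CCCC[Sn](CCCC)(CCCC)CO[C@@H]1C(C)=CC(C)(C)CC1
F2 | step 3 | [(1R)-2,6,6-trimethylcyclohex-2-en-1-yl]methanol | CC1=CCCC(C)(C)[C@H]1CO
F3 | step 3 | 1-methyl-4-({[(1R)-2,6,6-trimethylcyclohex-2-en-1-yl]methyl}sulfanyl)benzene | CC1=CCCC(C)(C)[C@H]1CSc1ccc(C)cc1
F4 | step 4 | (6R,6'R)-7,7'-bis(4-methylbenzenesulfonyl)-7,8,7',8'-tetrahydro-ε,ε-carotene-8,8'-dione | CC1=CCCC(C)(C)[C@H]1C(S(=O)(=O)c1ccc(C)cc1)C(=O)/C(C)=C/C=C/C(C)=C/C=C/C=C(C)/C=C/C=C(C)/C(=O)C(S(=O)(=O)c1ccc(C)cc1)[C@H]1C(C)=CCCC1(C)C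
F5 | step 4 | (6R,6'R)-7,7'-bis(4-methylbenzenesulfonyl)-7,8,7',8'-tetrahydro-ε,ε-carotene-8,8'-diol | CC1=CCCC(C)(C)[C@H]1C(S(=O)(=O)c1ccc(C)cc1)C(O)/C(C)=C/C=C/C(C)=C/C=C/C=C(C)/C=C/C=C(C)/C(O)C(S(=O)(=O)c1ccc(C)cc1)[C@H]1C(C)=CCCC1(C)C
F6 | step 5 | (3E)-5-[(tert-butyldimethylsilyl)oxy]-3-methyl-1-(4-methylbenzenesulfonyl)-1-[(1R)-2,6,6-trimethylcyclohex-2-en-1-yl]pent-3-en-2-yl benzoate | CC1=CCCC(C)(C)[C@H]1C(S(=O)(=O)c1ccc(C)cc1)C(OC(=O)c1ccccc1)/C(C)=C/CO[Si](C)(C)C(C)(C)C
F7 | step 5 | tert-butyldimethyl({(2E,4E)-3-methyl-5-[(1R)-2,6,6-trimethylcyclohex-2-en-1-yl]penta-2,4-dien-1-yl}oxy)silane | CC1=CCCC(C)(C)[C@H]1/C=C/C(C)=C/CO[Si](C)(C)C(C)(C)C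
F8 | step 5 | {(2E,4E)-3-methyl-5-[(1R)-2,6,6-trimethylcyclohex-2-en-1-yl]penta-2,4-dien-1-yl}triphenylphosphonium bromide | CC1=CCCC(C)(C)[C@H]1/C=C/C(C)=C/C[P+](c1ccccc1)(c1ccccc1)c1ccccc1.[Br-]
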